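**The pitfall.** Equivalents mislead when you plan a plate: ash has more of them than larch, 3.00 equiv against 2.00 equiv, yet a lower [X], 0.0360 M against 0.0980 M. In the proposed steps L is lost by meeting X, so sort by [X] as charged.

| flask | Q | X | remark | time |
|---|---|---|---|---|
| Tuesday's | 0.054 M | 2 equiv | run made earlier |  |
| ash | 0.012 M | 3.00 equiv |  | 25 h |
| alder | 0.049 M | 0.660 equiv |  | 25 h |
| cedar | 0.025 M | 0.500 equiv |  | 25 h |
| birch | 0.015 M | 0.500 equiv |  | 25 h |
| larch | 0.049 M | 2.00 equiv |  | 25 h |
| elm | 0.049 M | 1.30 equiv |  | 25 h |

Tuesday's run (percent of the Q charged)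

| time / h | L / % | D / % | Q / % |
|---|---|---|---|
| 1.00 | 13.5 | 1.3 | 64.2 |
| 2.00 | 22.6 | 2.1 | 55.8 |
| 3.00 | 30.8 | 3.0 | 50.4 |
| 4.00 | 37.9 | 4.9 | 43.9 |
| 5.00 | 42.3 | 6.2 | 37.2 |

(readings scatter by 1 percentage point)

- steps that have been proposed: Q -> L; Q <-> E; X + L -> D

* the flasks put in order of amount of L, in percent of the Q charged, best first, at 25 h (ash / alder / cedar / birch / larch / elm)
* the amount of L, in percent of the Q charged of the flask you put first, at 25 h
* the amount of L, in percent of the Q charged of the flask you put last, at 25 h

**The bite.** In Tuesday's run the area under L up to 5.00 h is 1.26 h, counted in units of the Q charged. D then stood at 6.2 %, so I read a pseudo-first-order loss of L of 0.0492 /h. What is neither L nor D, that is Q and E together, decays at 0.126 /h. L therefore arrives 7.95 h late on average, and 4.16 % should still be unfed at 25 h.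

Fold this into one number, the bite: [X] as charged divided by the [X] that gives a bite of one, 0.129 M. L is then what has been fed, times exp(−bite).

My reckoning gives birch a bite of 0.0583 and 90.4 % L, and larch a bite of 0.762 and 44.7 % L. Rising [X] runs birch, cedar, alder, ash, elm, larch.

**One number enough?** The bite holds X at its charge. Alder stands at a bite of 0.251 and ash at 0.280. Alder should spend a larger part of its X than ash, about 33.7 % against 8.14 %, so I expect the gap between these two flasks to widen and their order to stand.

**The forecast.** It gives birch > cedar > alder > ash > elm > larch, with 91 % (87 % to 94 %) on top and 45 % (36 % to 54 %) last, holding that “L is then set by the absolute X concentration”.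

**The result.** Birch gives 90.4 % and larch 47.0 %, in the order birch > cedar > alder > ash > elm > larch.

    Q → L (k = 0.179 /h)
    Q ⇌ E (K = 0.350, k = 1.07 /h)
    X + L → D (k = 0.484 /M/h)

Alder kept 69 % of its X and ash 92 %, with L at 76.0 % against 71.2 %. Now take two neighbours of birch: one with Q at 0.037 M, equivalents held, and one with X at 1.20 equiv. Their bites are 0.144 and 0.140, which give 83.0 % and 83.3 % L. They keep 75 % and 89 % of their X, and they stand at 83.6 % and 82.9 % L.

Readings and results come from a simulation from invented constants, and the scatter is random.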